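**Retrosynthetic overview** (ring atoms of all intermediates carry the target numbering: C1/C10 epoxide, C14 = CHO carbon on C10, C4(Me)=C5, C6 and C8 acetoxy, C7 isopropyl)
1. Feature: the methyl-bearing olefinic C4 and the oxygenated C8 face each other across the ten-membered ring. A C4–C8 bond plus a leaving group on C5 therefore defines a cis-fused five–seven bicycle (cyclopentane C4–C5–C6–C7–C8, cycloheptene C4–C3–C2–C1=C10–C9–C8) whose Grob fragmentation returns (E)-C4=C5 and the C8 carbonyl.
2. End game: target ⇐ Sharpless epoxidation and C14 oxidation ⇐ diacetate ⇐ hydroxyl-directed 1,3-anti reduction of the C8 ketone of the ten-membered ketone 28.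
3. 28 ⇐ fragmentation of hydroazulene mesylate 26 ⇐ ring-closing metathesis (C1=C10) ⇐ allyl addition (C8–C9) to cyclopentanone 20.
4. 20 ⇐ 2-methylcyclopentane-1,3-dione: enzymatic desymmetrisation fixes C4, and the temporary C8 carbinol steers anti conjugate addition of isopropyl (C7). Hydroxylation with inversion (C6) and ketone reduction (C5) then place Me, OMs, OTBS and i-Pr on one face, and allyl addition anti to i-Pr puts the C8 hydroxyl there too.
5. Ring order: cyclopentane (purchased) → seven-membered ring (metathesis) → ten-membered ring (fragmentation) → epoxide.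

Key step: step 18

Assumption: baker's yeast reduces dione 4 with the sense known for the 2-allyl analogue (hydride from the methyl face to one enantiotopic carbonyl, giving the (2S,3S)-ketol); a ketoreductase of the same sense may replace it.

Step 1
Reactants: 1 2-methylcyclopentane-1,3-dione; 2 acrolein
Product: 3 3-(1-methyl-2,5-dioxocyclopentyl)propanal
Conditions: H2O, rt
Reagents that add atoms: none
Why: Michael addition of the acidic cyclic 1,3-dione to acrolein in water gives the C-alkylated dione; no stereocentre is formed.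

Step 2
Reactants: 3 3-(1-methyl-2,5-dioxocyclopentyl)propanal
Product: 4 2-(but-3-en-1-yl)-2-methylcyclopentane-1,3-dione
Conditions: Ph3PCH3Br, KHMDS, THF, −78 → 0 °C (1.0 equiv of preformed ylide)
Reagents that add atoms: methyltriphenylphosphonium bromide, C[P+](c1ccccc1)(c1ccccc1)c1ccccc1.[Br-]
Why: Wittig methylenation is selective for the aldehyde over the two neopentyl ketones at low temperature.

Step 3
Reactants: 4 2-(but-3-en-1-yl)-2-methylcyclopentane-1,3-dione
Product: 5 (2S,3S)-2-(but-3-en-1-yl)-3-hydroxy-2-methylcyclopentan-1-one (C8 hydroxyl cis to the butenyl chain)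
Conditions: baker's yeast (Saccharomyces cerevisiae), sucrose, H2O, 30 °C
Reagents that add atoms: none
Why: Enzymatic desymmetrising carbonyl reduction delivers hydride to one enantiotopic carbonyl from the methyl face, which sets C4 (S) and the temporary C8 carbinol (S, hydroxyl cis to butenyl).

Step 4
Reactants: 5 (2S,3S)-ketol
Product: 6 (2S,3S)-2-(but-3-en-1-yl)-2-methyl-3-(triethylsilyloxy)cyclopentan-1-one
Conditions: TESCl, imidazole, DMF, 0 °C → rt
Reagents that add atoms: chlorotriethylsilane, CC[Si](Cl)(CC)CC
Why: Silylation of the secondary alcohol blocks retro-aldol cleavage and supplies the bulky C8 substituent that directs step 6.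

Step 5
Reactants: 6 TES ether
Product: 8 (4S,5S)-5-(but-3-en-1-yl)-5-methyl-4-(triethylsilyloxy)cyclopent-2-en-1-one (C5 ketone, C6=C7), via lithium enolate 7 (not isolated)
Conditions: LDA, THF, −78 °C; then PhS(Cl)=N-t-Bu, −78 °C
Reagents that add atoms: none
Why: Mukaiyama dehydrogenation: the C6 enolate (the only α-position with hydrogens) is sulfinimidoylated and undergoes syn-elimination at −78 °C, leaving the terminal alkene untouched.

Step 6
Reactants: 8 enone; 9 isopropylmagnesium chloride
Product: 10 C5 trimethylsilyl enol ether (C5=C6) carrying the C7 isopropyl group trans to the C8 OTES group and cis to the C4 methyl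
Conditions: CuBr·SMe2 (10 mol %), TMSCl, THF, −78 °C; Et3N, pentane work-up
Reagents that add atoms: chlorotrimethylsilane, C[Si](C)(C)Cl
Why: Copper-catalysed, TMSCl-accelerated conjugate addition to the 4-silyloxycyclopentenone occurs anti to the adjacent C8 silyloxy group, which sets C7, and the enolate is trapped as its silyl enol ether.

Step 7
Reactants: 10 silyl enol ether
Product: 12 α-hydroxy ketone with the C6 hydroxyl trans to the C7 isopropyl group, via α-trimethylsilyloxy ketone 11 (not isolated)
Conditions: mCPBA, NaHCO3, CH2Cl2, −20 °C; then K2CO3, MeOH, 0 °C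
Reagents that add atoms: 3-chloroperbenzoic acid, OOC(=O)c1cccc(Cl)c1
Why: Rubottom oxidation: the electron-rich enol ether is epoxidised in preference to the terminal alkene and from the face opposite the adjacent isopropyl group, so the C6 oxygen arrives trans to isopropyl.

Step 8
Reactants: 12 trans α-hydroxy ketone
Product: 15 α-hydroxy ketone with the C6 hydroxyl cis to the C7 isopropyl group, via C6 triflate 13 (not isolated), via C6 nitrite ester 14 (not isolated)
Conditions: Tf2O, pyridine, CH2Cl2, −30 °C; then Bu4NNO2, DMF, rt; aqueous work-up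
Reagents that add atoms: tetrabutylammonium nitrite, CCCC[N+](CCCC)(CCCC)CCCC.[O-]N=O
Why: Lattrell–Dax inversion: SN2 displacement of the carbonyl-activated secondary triflate by nitrite oxygen, then hydrolysis of the nitrite ester, inverts C6 and places the hydroxyl cis to isopropyl as the target requires.

Step 9
Reactants: 15 cis α-hydroxy ketone
Product: 16 C6 tert-butyldimethylsilyl ether of 15
Conditions: TBSOTf, 2,6-lutidine, CH2Cl2, −78 → 0 °C
Reagents that add atoms: tert-butyldimethylsilyl trifluoromethanesulfonate, CC(C)(C)[Si](C)(C)OS(=O)(=O)C(F)(F)F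
Why: Silylation of the hindered secondary alcohol with the silyl triflate under non-epimerising conditions.

Step 10
Reactants: 16 α-silyloxy ketone
Product: 17 C5 alcohol with the hydroxyl cis to the C4 methyl, the C6 OTBS and the C7 isopropyl groups
Conditions: NaBH4, MeOH, −20 → 0 °C
Reagents that add atoms: none
Why: Hydride reduction of the α-silyloxy ketone from the face opposite the adjacent OTBS group and the C4 methyl (Felkin-type, sterically reinforced) gives the C5 alcohol cis to methyl, the relationship that later dictates the E olefin.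

Step 11
Reactants: 17 C5 alcohol
Product: 18 C5 methanesulfonate
Conditions: MsCl, Et3N, CH2Cl2, 0 °C
Reagents that add atoms: methanesulfonyl chloride, CS(=O)(=O)Cl
Why: Mesylation through the sulfene installs the nucleofuge on the neopentyl secondary alcohol with retention at C5.

Step 12
Reactants: 18 mesylate
Product: 19 C8 secondary alcohol (TES removed; C6 OTBS and C5 OMs retained)
Conditions: PPTS, MeOH/CH2Cl2, 0 °C → rt
Reagents that add atoms: none
Why: Acid-catalysed methanolysis removes the triethylsilyl ether selectively, because the hindered secondary TBS ether and the mesylate are stable to PPTS.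

Step 13
Reactants: 19 C8 alcohol
Product: 20 C8 ketone (2-(but-3-enyl)-2-methylcyclopentanone carrying C5 OMs, C6 OTBS and C7 i-Pr all cis to the methyl)
Conditions: Dess–Martin periodinane, NaHCO3, CH2Cl2, 0 °C → rt
Reagents that add atoms: none
Why: Dess–Martin oxidation under buffered, non-basic conditions gives the ketone without epimerising C7 or eliminating the β-silyloxy group, and C4 has no hydrogen so the β-mesylate cannot eliminate.

Step 14
Reactants: 21 2-methylenepropane-1,3-diol
Product: 22 2-{[(4-methoxybenzyl)oxy]methyl}prop-2-en-1-ol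
Conditions: NaH, PMBCl, THF/DMF, 0 °C (diol in excess)
Reagents that add atoms: 4-methoxybenzyl chloride, COc1ccc(CCl)cc1
Why: Williamson mono-etherification of the symmetrical diol used in excess.

Step 15
Reactants: 22 mono-PMB ether
Product: 23 1-({[2-(bromomethyl)prop-2-en-1-yl]oxy}methyl)-4-methoxybenzene
Conditions: CBr4, PPh3, CH2Cl2, 0 °C
Reagents that add atoms: carbon tetrabromide, BrC(Br)(Br)Br
Why: Appel bromination of the primary allylic alcohol.

Step 16
Reactants: 20 C8 ketone; 23 allylic bromide
Product: 25 tertiary C8 alcohol with the hydroxyl on the face of the methyl group and the 2-(PMBOCH2)allyl chain cis to the butenyl chain, via allylzinc bromide 24 (not isolated)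
Conditions: Zn dust, THF/sat. aq NH4Cl, rt
Reagents that add atoms: none
Why: Barbier allylation: the allylzinc adds to the hindered ketone from the face opposite the C7 isopropyl, C6 OTBS and C5 OMs groups, which sets C8, and the aqueous medium protonates the alkoxide at once so that it cannot fragment.

Step 17
Reactants: 25 diene
Product: 26 cis-fused hydroazulene: C8 hydroxyl, C5 mesylate, C4 methyl, C6 OTBS and C7 isopropyl all on one face of the cyclopentane, C1=C10 in the seven-membered ring with CH2OPMB on C10
Conditions: Grubbs II (5 mol %), CH2Cl2 (2 mM), 40 °C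
Reagents that add atoms: none
Why: Ring-closing metathesis of the two cis-disposed chains (mono- and 1,1-disubstituted alkenes) closes the seven-membered ring, in which the trisubstituted C1=C10 olefin is necessarily cis.

Step 18
Reactants: 26 hydroazulene C8-hydroxy C5-mesylate
Product: 28 (4E)-cyclodeca-1(10),4-dien-8-one with C6 OTBS, C7 isopropyl and CH2OPMB on C10, via potassium alkoxide 27 (not isolated)
Conditions: t-BuOK (1.05 equiv), THF, −20 → 0 °C; pH 7 buffer
Reagents that add atoms: none
Why: Deprotonation gives the C8 alkoxide, whose lone pair pushes into the C4–C8 σ bond as that bond breaks and the pseudo-equatorial C5 mesylate departs in one anti-periplanar event, forming the C8 ketone and the C4=C5 π bond; this is a Wharton–Grob fragmentation of a cyclic 1,3-diol monosulfonate, the closest known type being the fragmentation of bicyclic γ-mesyloxy alkoxides to medium-ring alkenones. No ring is closed by bond formation: the ten-membered ring is unveiled by scission of the fusion bond of the five–seven bicycle whose seven-membered ring was closed in step 17. No stereocentre is created; C4, C5 and C8 are erased and C6 and C7 pass through unchanged. The step needs E geometry at C4=C5 and fragmentation in preference to substitution or elimination: the mesylate is cis to the C4 methyl, so anti-periplanar cleavage leaves C6 cis to the methyl and trans to C3 (E), while C1=C10 keeps the cis geometry imposed by the seven-membered ring. The alkoxide and the mesylate lie on the same face of the cyclopentane, which rules out intramolecular displacement, and one equivalent of base at low temperature leaves no base to enolise the ketone.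

Step 19
Reactants: 28 silyloxy ketone
Product: 29 β-hydroxy ketone (free C6 hydroxyl)
Conditions: HF·pyridine, pyridine, THF, 0 °C → rt
Reagents that add atoms: none
Why: Buffered fluoride desilylation frees the allylic C6 alcohol without the retro-aldol or elimination that basic fluoride would cause in a β-hydroxy ketone.

Step 20
Reactants: 29 β-hydroxy ketone
Product: 30 C6,C8 1,3-anti diol
Conditions: Me4NBH(OAc)3, MeCN/AcOH, −30 °C
Reagents that add atoms: none
Why: Evans–Saksena reduction: the C6 hydroxyl binds the acetoxyborohydride and delivers hydride intramolecularly through a chair six-membered transition state, giving the 1,3-anti diol and hence the C8 configuration of the target.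

Step 21
Reactants: 30 diol
Product: 31 C6,C8 diacetate
Conditions: Ac2O, pyridine, DMAP, CH2Cl2, rt
Reagents that add atoms: acetic anhydride, CC(=O)OC(C)=O
Why: DMAP-catalysed acetylation of both secondary alcohols.

Step 22
Reactants: 31 PMB ether
Product: 32 C14 allylic alcohol
Conditions: DDQ, CH2Cl2/pH 7 buffer, 0 °C
Reagents that add atoms: none
Why: Oxidative PMB cleavage by DDQ (hydride abstraction, hydrolysis of the oxocarbenium ion) leaves the acetates and olefins untouched.

Step 23
Reactants: 32 allylic alcohol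
Product: 33 (1R,10R)-1,10-epoxy alcohol
Conditions: Ti(Oi-Pr)4 (cat.), D-(−)-diethyl tartrate (cat.), t-BuOOH, 4 Å MS, CH2Cl2, −20 °C
Reagents that add atoms: tert-butyl hydroperoxide, CC(C)(C)OO
Why: Sharpless asymmetric epoxidation: titanium binds the allylic alcohol so only C1=C10 reacts, and D-(−)-tartrate delivers oxygen to the face that gives the (2R,3R)-type epoxy alcohol of an E-2,3-disubstituted allylic alcohol, here the 1R,10R epoxide (10S once C14 is the aldehyde).

Step 24
Reactants: 33 epoxy alcohol
Product: 34 target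
Conditions: Dess–Martin periodinane, NaHCO3, CH2Cl2, 0 °C
Reagents that add atoms: none
Why: Buffered Dess–Martin oxidation converts the primary epoxy alcohol into the aldehyde without touching any stereocentre.

**Compound list**
1 | 2-methylcyclopentane-1,3-dione | CC1C(=O)CCC1=O | starting material
2 | acrolein | C=CC=O | starting material
3 | 3-(1-methyl-2,5-dioxocyclopentyl)propanal | CC1(CCC=O)C(=O)CCC1=O | intermediate
4 | 2-(but-3-en-1-yl)-2-methylcyclopentane-1,3-dione | CC1(CCC=C)C(=O)CCC1=O | intermediate
5 | (2S,3S)-2-(but-3-en-1-yl)-3-hydroxy-2-methylcyclopentan-1-one | C[C@]1(CCC=C)[C@@H](O)CCC1=O | intermediate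
6 | (2S,3S)-2-(but-3-en-1-yl)-2-methyl-3-(triethylsilyloxy)cyclopentan-1-one | C[C@]1(CCC=C)[C@@H](O[Si](CC)(CC)CC)CCC1=O | intermediate
7 | lithium enolate of 6 (C5–O⁻, C5=C6) | [Li+].C[C@]1(CCC=C)[C@@H](O[Si](CC)(CC)CC)CC=C1[O-] | intermediate
8 | (4S,5S)-5-(but-3-en-1-yl)-5-methyl-4-(triethylsilyloxy)cyclopent-2-en-1-one | C[C@]1(CCC=C)[C@@H](O[Si](CC)(CC)CC)C=CC1=O | intermediate
9 | isopropylmagnesium chloride | CC(C)[Mg]Cl | starting material
10 | C5 trimethylsilyl enol ether, C7 i-Pr trans to C8 OTES | C[C@]1(CCC=C)[C@@H](O[Si](CC)(CC)CC)[C@H](C(C)C)C=C1O[Si](C)(C)C | intermediate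
11 | α-trimethylsilyloxy ketone, C6 OTMS trans to i-Pr | C[C@]1(CCC=C)[C@@H](O[Si](CC)(CC)CC)[C@H](C(C)C)[C@@H](O[Si](C)(C)C)C1=O | intermediate
12 | α-hydroxy ketone, C6 OH trans to i-Pr | C[C@]1(CCC=C)[C@@H](O[Si](CC)(CC)CC)[C@H](C(C)C)[C@@H](O)C1=O | intermediate
13 | C6 triflate of 12 | C[C@]1(CCC=C)[C@@H](O[Si](CC)(CC)CC)[C@H](C(C)C)[C@@H](OS(=O)(=O)C(F)(F)F)C1=O | intermediate
14 | C6 nitrite ester, inverted | C[C@]1(CCC=C)[C@@H](O[Si](CC)(CC)CC)[C@H](C(C)C)[C@H](ON=O)C1=O | intermediate
15 | α-hydroxy ketone, C6 OH cis to i-Pr | C[C@]1(CCC=C)[C@@H](O[Si](CC)(CC)CC)[C@H](C(C)C)[C@H](O)C1=O | intermediate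
16 | C6 TBS ether of 15 | C[C@]1(CCC=C)[C@@H](O[Si](CC)(CC)CC)[C@H](C(C)C)[C@H](O[Si](C)(C)C(C)(C)C)C1=O | intermediate
17 | C5 alcohol, OH cis to Me, OTBS and i-Pr | C[C@]1(CCC=C)[C@@H](O[Si](CC)(CC)CC)[C@H](C(C)C)[C@H](O[Si](C)(C)C(C)(C)C)[C@@H]1O | intermediate
18 | C5 mesylate of 17 | C[C@]1(CCC=C)[C@@H](O[Si](CC)(CC)CC)[C@H](C(C)C)[C@H](O[Si](C)(C)C(C)(C)C)[C@@H]1OS(C)(=O)=O | intermediate
19 | C8 alcohol (TES removed) | C[C@]1(CCC=C)[C@@H](O)[C@H](C(C)C)[C@H](O[Si](C)(C)C(C)(C)C)[C@@H]1OS(C)(=O)=O | intermediate
20 | C8 ketone | C[C@]1(CCC=C)C(=O)[C@H](C(C)C)[C@H](O[Si](C)(C)C(C)(C)C)[C@@H]1OS(C)(=O)=O | intermediate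
21 | 2-methylenepropane-1,3-diol | C=C(CO)CO | starting material
22 | 2-{[(4-methoxybenzyl)oxy]methyl}prop-2-en-1-ol | C=C(CO)COCc1ccc(OC)cc1 | intermediate
23 | 1-({[2-(bromomethyl)prop-2-en-1-yl]oxy}methyl)-4-methoxybenzene | C=C(CBr)COCc1ccc(OC)cc1 | intermediate
24 | {2-[(4-methoxybenzyloxy)methyl]allyl}zinc bromide | C=C(C[Zn]Br)COCc1ccc(OC)cc1 | intermediate
25 | tertiary C8 alcohol, allyl chain cis to butenyl | C[C@]1(CCC=C)[C@@](O)(CC(=C)COCc2ccc(OC)cc2)[C@H](C(C)C)[C@H](O[Si](C)(C)C(C)(C)C)[C@@H]1OS(C)(=O)=O | intermediate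
26 | cis-fused hydroazulene C8-hydroxy C5-mesylate | C[C@]12CC/C=C(/COCc3ccc(OC)cc3)C[C@@]1(O)[C@H](C(C)C)[C@H](O[Si](C)(C)C(C)(C)C)[C@@H]2OS(C)(=O)=O | intermediate
27 | potassium C8 alkoxide of 26 | [K+].C[C@]12CC/C=C(/COCc3ccc(OC)cc3)C[C@@]1([O-])[C@H](C(C)C)[C@H](O[Si](C)(C)C(C)(C)C)[C@@H]2OS(C)(=O)=O | intermediate
28 | (4E)-cyclodeca-1(10),4-dien-8-one, C6 OTBS, C7 i-Pr, C10 CH2OPMB | CC(C)(C)[Si](C)(C)O[C@@H]1/C=C(\C)CC/C=C(/COCc2ccc(OC)cc2)CC(=O)[C@@H]1C(C)C | intermediate
29 | C6-hydroxy C8-ketone | O[C@@H]1/C=C(\C)CC/C=C(/COCc2ccc(OC)cc2)CC(=O)[C@@H]1C(C)C | intermediate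
30 | C6,C8 anti-diol | O[C@@H]1/C=C(\C)CC/C=C(/COCc2ccc(OC)cc2)C[C@@H](O)[C@@H]1C(C)C | intermediate
31 | C6,C8 diacetate, C14 OPMB | CC(=O)O[C@@H]1/C=C(\C)CC/C=C(/COCc2ccc(OC)cc2)C[C@@H](OC(C)=O)[C@@H]1C(C)C | intermediate
32 | C14 allylic alcohol diacetate | CC(=O)O[C@@H]1/C=C(\C)CC/C=C(/CO)C[C@@H](OC(C)=O)[C@@H]1C(C)C | intermediate
33 | (1R,10R)-epoxy alcohol diacetate | CC(=O)O[C@@H]1/C=C(\C)CC[C@H]2O[C@@]2(CO)C[C@@H](OC(C)=O)[C@@H]1C(C)C | intermediate
34 | target | CC(=O)O[C@@H]1/C=C(\C)CC[C@H]2O[C@@]2(C=O)C[C@@H](OC(C)=O)[C@@H]1C(C)C | target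

**Step count**
Total: 24 steps. Longest linear sequence: 22 steps (steps 1–13 and 16–24).

**Steps most likely to fail**

Step 18 (fragmentation). In a cyclopentane the C5–O bond can approach but not reach full anti-periplanarity with the C4–C8 bond, so heterolysis may be slow. Silyl migration from O6 to the alkoxide, and enolisation or β-elimination of the ketone once it forms, could then compete. The fallback sets out from 17 and returns at 28; it uses a triflate made in situ from the free 1,3-diol, a far better nucleofuge that needs no strong base. Alcohol 17 is acetylated (Ac2O, pyridine, DMAP) to the C5 acetate F1. The TES ether is cleaved (PPTS, MeOH) to the C8 alcohol F2, which is oxidised (Dess–Martin periodinane) to the ketone F3. Zinc-mediated addition of 23 gives the tertiary alcohol F4, and ring-closing metathesis gives the hydroazulene acetate F5. Methanolysis (K2CO3, MeOH) frees the C5,C8-diol F6. Tf2O and 2,6-lutidine in CH2Cl2 at −78 °C convert the secondary C5 hydroxyl into the C5 triflate F7, which is not isolated and should fragment under the amine base to 28.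

Step 8 (inversion at C6). Backside attack must come from the face that carries the C7 isopropyl group, so substitution may be slow. Decomposition of the α-keto triflate or N-attack of nitrite could then overtake it. The fallback sets out from 12 and returns at 16; it replaces substitution by enolate protonation. Alcohol 12 is silylated (TBSOTf, 2,6-lutidine) to the trans α-silyloxy ketone F8. Deprotonation (LDA, THF, −78 °C) gives the lithium enolate F9, which is protonated at −78 °C by 2,6-di-tert-butyl-4-methylphenol from the face opposite the isopropyl group; this places the silyloxy group cis to isopropyl and gives 16.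

Step 23 (epoxidation). The conformation of the ten-membered ring may expose one face of C1=C10 so strongly that substrate bias opposes the tartrate, leading to poor facial selectivity or a stalled reaction. The fallback sets out from 32 and returns at 34; it inverts the order of oxidation and epoxidation. Alcohol 32 is oxidised (MnO2, CH2Cl2) to the enal F10. The enal is epoxidised with aqueous H2O2 under iminium catalysis by a 9-amino-9-deoxy-epi-cinchona alkaloid salt, the pseudo-enantiomer being chosen for the 1R,10S epoxide, which gives 34 directly.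

**Further compounds**
F1 | step 18 | C5 acetate of 17 | C[C@]1(CCC=C)[C@@H](O[Si](CC)(CC)CC)[C@H](C(C)C)[C@H](O[Si](C)(C)C(C)(C)C)[C@@H]1OC(C)=O
F2 | step 18 | C8 alcohol, C5 acetate | C[C@]1(CCC=C)[C@@H](O)[C@H](C(C)C)[C@H](O[Si](C)(C)C(C)(C)C)[C@@H]1OC(C)=O
F3 | step 18 | C8 ketone, C5 acetate | C[C@]1(CCC=C)C(=O)[C@H](C(C)C)[C@H](O[Si](C)(C)C(C)(C)C)[C@@H]1OC(C)=O
F4 | step 18 | tertiary C8 alcohol, C5 acetate | C[C@]1(CCC=C)[C@@](O)(CC(=C)COCc2ccc(OC)cc2)[C@H](C(C)C)[C@H](O[Si](C)(C)C(C)(C)C)[C@@H]1OC(C)=O
F5 | step 18 | hydroazulene C8-hydroxy C5-acetate | C[C@]12CC/C=C(/COCc3ccc(OC)cc3)C[C@@]1(O)[C@H](C(C)C)[C@H](O[Si](C)(C)C(C)(C)C)[C@@H]2OC(C)=O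
F6 | step 18 | hydroazulene C5,C8-diol | C[C@]12CC/C=C(/COCc3ccc(OC)cc3)C[C@@]1(O)[C@H](C(C)C)[C@H](O[Si](C)(C)C(C)(C)C)[C@@H]2O
F7 | step 18 | hydroazulene C8-hydroxy C5-triflate | C[C@]12CC/C=C(/COCc3ccc(OC)cc3)C[C@@]1(O)[C@H](C(C)C)[C@H](O[Si](C)(C)C(C)(C)C)[C@@H]2OS(=O)(=O)C(F)(F)F
F8 | step 8 | trans α-(tert-butyldimethylsilyloxy) ketone | C[C@]1(CCC=C)[C@@H](O[Si](CC)(CC)CC)[C@H](C(C)C)[C@@H](O[Si](C)(C)C(C)(C)C)C1=O
F9 | step 8 | lithium enolate of F8 | [Li+].C[C@]1(CCC=C)[C@@H](O[Si](CC)(CC)CC)[C@H](C(C)C)C(O[Si](C)(C)C(C)(C)C)=C1[O-]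
F10 | step 23 | C14 enal diacetate | CC(=O)O[C@@H]1/C=C(\C)CC/C=C(/C=O)C[C@@H](OC(C)=O)[C@@H]1C(C)C
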